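**Retrosynthetic overview**
1. Last bond: the C(=O)–cyclopropyl bond, made by a Pd/Cu-mediated thioester–boronic acid coupling that joins a west thioester (cinnamate–lactate) with an east trans-cyclopropylboronic acid (carbinol–lactone) and gives the target directly.
2. West fragment: Mitsunobu esterification (inversion) of S-phenyl (R)-thiolactate with (Z)-4-methoxycinnamic acid; the acid comes from anisole by para-iodination, Sonogashira coupling with ethyl propiolate, Lindlar reduction and saponification.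
3. East fragment: the cyclopropane comes from a ligand-controlled Simmons–Smith reaction on an (E)-γ-boryl allylic alcohol, itself made by Zr-catalysed hydroboration of a terminal alkyne.
4. The dihydropyranone comes from epoxide opening with lithium ethyl propiolate, Lindlar reduction and lactonisation; both oxygen-bearing stereocentres come from a Sharpless kinetic resolution of the acrolein/trimethylsilylacetylene adduct.
5. Ring order: lactone ring first, cyclopropane second; the anisole ring is bought.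

Assumption: the target is taken exactly as the given SMILES, that is (R) at the lactone carbon, (S) at the carbinol, (1S,2S) at the cyclopropane, (S) at the lactate carbon and a Z enoate.

**Step 1**
Reactants: 1 anisole
Product: 2 4-iodoanisole
Conditions: NIS (1.05 equiv), TFA (10 mol %), MeCN, rt
Reagents that add atoms: N-iodosuccinimide O=C1CCC(=O)N1I
Why: Electrophilic aromatic iodination in which the methoxy group directs the iodonium equivalent almost exclusively to the para position.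

**Step 2**
Reactants: 2 4-iodoanisole; 3 ethyl propiolate
Product: 4 ethyl 3-(4-methoxyphenyl)prop-2-ynoate
Conditions: PdCl2(PPh3)2 (2 mol %), CuI (4 mol %), K2CO3, THF, 65 °C
Reagents that add atoms: none
Why: Sonogashira coupling, run with an inorganic base because amines add to the propiolate in a conjugate fashion.

**Step 3**
Reactants: 4 ethyl 3-(4-methoxyphenyl)prop-2-ynoate
Product: 5 ethyl (2Z)-3-(4-methoxyphenyl)prop-2-enoate
Conditions: H2 (1 atm), Pd/CaCO3–Pb(OAc)2 (Lindlar catalyst), quinoline, EtOAc, rt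
Reagents that add atoms: none
Why: Lindlar semi-hydrogenation delivers both hydrogens to the same face of the alkyne and so fixes the Z geometry of the cinnamate.

**Step 4**
Reactants: 5 ethyl (2Z)-3-(4-methoxyphenyl)prop-2-enoate
Product: 6 (2Z)-3-(4-methoxyphenyl)prop-2-enoic acid
Conditions: LiOH, THF/H2O, 0 °C to rt; then 1 M HCl
Reagents that add atoms: lithium hydroxide [Li+].[OH-]
Why: Mild saponification cleaves the ethyl ester without Z to E isomerisation.

**Step 5**
Reactants: 7 methyl (2R)-2-hydroxypropanoate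
Product: 8 S-phenyl (2R)-2-hydroxypropanethioate
Conditions: AlMe3, PhSH (2.5 equiv each), CH2Cl2, 0 °C to rt; aq. HCl
Reagents that add atoms: thiophenol Sc1ccccc1
Why: Aluminium thiolate ester-to-thioester exchange (Me2AlSPh), in which the aluminium alkoxide of the α-hydroxy ester delivers the thiolate to the chelated carbonyl and the stereocentre is not touched.

**Step 6**
Reactants: 6 (2Z)-3-(4-methoxyphenyl)prop-2-enoic acid; 8 S-phenyl (2R)-2-hydroxypropanethioate
Product: 9 S-phenyl (2S)-2-{[(2Z)-3-(4-methoxyphenyl)prop-2-enoyl]oxy}propanethioate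
Conditions: PPh3, DIAD, THF, 0 °C
Reagents that add atoms: none
Why: Mitsunobu esterification, in which the carboxylate displaces the activated hydroxyl by SN2 and inverts (R) to the required (S) lactate centre, while avoiding the acyl-transfer catalysts that isomerise Z-cinnamates.

**Step 7**
Reactants: 10 ethynyl(trimethyl)silane; 11 acrolein
Product: 13 rac-5-(trimethylsilyl)pent-1-en-4-yn-3-ol, via lithium silylacetylide 12 (not isolated)
Conditions: n-BuLi, THF, −78 °C; then 11; aq. NH4Cl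
Reagents that add atoms: none
Why: 1,2-Addition of a hard lithium acetylide to the aldehyde of acrolein gives the racemic enynol.

**Step 8**
Reactants: 13 rac-5-(trimethylsilyl)pent-1-en-4-yn-3-ol
Product: 14 (1S)-1-[(2R)-oxiran-2-yl]-3-(trimethylsilyl)prop-2-yn-1-ol
Conditions: Ti(OiPr)4 (15 mol %), L-(+)-DIPT (18 mol %), t-BuOOH (0.55 equiv), 4 Å MS, CH2Cl2, −20 °C
Reagents that add atoms: tert-butyl hydroperoxide CC(C)(C)OO
Why: Sharpless asymmetric epoxidation run as a kinetic resolution, in which the (R)-enynol reacts fast with the L-(+)-tartrate catalyst and is epoxidised to the anti (erythro) epoxy alcohol, setting the future lactone carbon as (R) next to the (S) carbinol, while the slow (S)-enantiomer of 13 stays behind (yield at most 50 %).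

**Step 9**
Reactants: 14 (1S)-1-[(2R)-oxiran-2-yl]-3-(trimethylsilyl)prop-2-yn-1-ol
Product: 15 tert-butyl(dimethyl){[(1S)-1-[(2R)-oxiran-2-yl]-3-(trimethylsilyl)prop-2-yn-1-yl]oxy}silane
Conditions: TBSCl, imidazole, DMF, rt
Reagents that add atoms: tert-butyldimethylsilyl chloride CC(C)(C)[Si](C)(C)Cl
Why: Silyl ether formation blocks the carbinol oxygen so that only the hydroxyl freed in the next step can lactonise.

**Step 10**
Reactants: 15 tert-butyl(dimethyl){[(1S)-1-[(2R)-oxiran-2-yl]-3-(trimethylsilyl)prop-2-yn-1-yl]oxy}silane; 3 ethyl propiolate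
Product: 17 ethyl (5R,6S)-6-{[tert-butyl(dimethyl)silyl]oxy}-5-hydroxy-8-(trimethylsilyl)octa-2,7-diynoate, via lithium ethyl propiolate 16 (not isolated)
Conditions: 3, n-BuLi, THF, −78 °C; BF3·OEt2; then 15, −78 °C
Reagents that add atoms: none
Why: Yamaguchi–Hirao alkynylation, in which the BF3-activated epoxide is opened by SN2 at its terminal carbon so that neither stereocentre is touched.

**Step 11**
Reactants: 17 ethyl (5R,6S)-6-{[tert-butyl(dimethyl)silyl]oxy}-5-hydroxy-8-(trimethylsilyl)octa-2,7-diynoate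
Product: 19 (6R)-6-[(1S)-1-{[tert-butyl(dimethyl)silyl]oxy}-3-(trimethylsilyl)prop-2-yn-1-yl]-5,6-dihydro-2H-pyran-2-one, via Z-hydroxy enoate 18 (not isolated)
Conditions: H2 (1 atm), Pd/CaCO3–Pb(OAc)2 (Lindlar catalyst), quinoline, EtOAc, rt; then PPTS (cat.), benzene, 60 °C
Reagents that add atoms: none
Why: Lindlar semi-hydrogenation reduces the unhindered, electron-poor ynoate in preference to the hindered silyl alkyne, and the resulting Z-enoate is placed for acid-catalysed lactonisation to the six-membered ring.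

**Step 12**
Reactants: 19 (6R)-6-[(1S)-1-{[tert-butyl(dimethyl)silyl]oxy}-3-(trimethylsilyl)prop-2-yn-1-yl]-5,6-dihydro-2H-pyran-2-one
Product: 20 (6R)-6-[(1S)-1-{[tert-butyl(dimethyl)silyl]oxy}prop-2-yn-1-yl]-5,6-dihydro-2H-pyran-2-one
Conditions: AgNO3 (20 mol %), acetone/H2O, rt
Reagents that add atoms: none
Why: Silver-catalysed protodesilylation cleaves only the alkynyl C–Si bond under neutral conditions that spare the lactone and the silyl ether.

**Step 13**
Reactants: 20 (6R)-6-[(1S)-1-{[tert-butyl(dimethyl)silyl]oxy}prop-2-yn-1-yl]-5,6-dihydro-2H-pyran-2-one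
Product: 21 (6R)-6-[(1S,2E)-1-{[tert-butyl(dimethyl)silyl]oxy}-3-(4,4,5,5-tetramethyl-1,3,2-dioxaborolan-2-yl)prop-2-en-1-yl]-5,6-dihydro-2H-pyran-2-one
Conditions: HBpin (1.5 equiv), Cp2Zr(H)Cl (10 mol %), Et3N (10 mol %), CH2Cl2, 40 °C
Reagents that add atoms: pinacolborane CC1(C)OBOC1(C)C
Why: Zirconium-catalysed alkyne hydroboration (hydrozirconation then Zr-to-B exchange) adds H and B syn with boron at the terminal carbon and gives the E-alkenyl boronate.

**Step 14**
Reactants: 21 (6R)-6-[(1S,2E)-1-{[tert-butyl(dimethyl)silyl]oxy}-3-(4,4,5,5-tetramethyl-1,3,2-dioxaborolan-2-yl)prop-2-en-1-yl]-5,6-dihydro-2H-pyran-2-one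
Product: 22 (6R)-6-[(1S,2E)-1-hydroxy-3-(4,4,5,5-tetramethyl-1,3,2-dioxaborolan-2-yl)prop-2-en-1-yl]-5,6-dihydro-2H-pyran-2-one
Conditions: HF·pyridine, pyridine, THF, 0 °C to rt
Reagents that add atoms: none
Why: Buffered fluoride desilylation frees the allylic hydroxyl needed to direct the cyclopropanation and leaves the lactone and the pinacol boronate intact.

**Step 15**
Reactants: 22 (6R)-6-[(1S,2E)-1-hydroxy-3-(4,4,5,5-tetramethyl-1,3,2-dioxaborolan-2-yl)prop-2-en-1-yl]-5,6-dihydro-2H-pyran-2-one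
Product: 23 (6R)-6-{(S)-hydroxy[(1S,2S)-2-(4,4,5,5-tetramethyl-1,3,2-dioxaborolan-2-yl)cyclopropyl]methyl}-5,6-dihydro-2H-pyran-2-one
Conditions: Et2Zn, CH2I2, DME, CH2Cl2, −10 °C [Zn(CH2I)2·DME]; (4R,5R)-2-butyl-N,N,N',N'-tetramethyl-1,3,2-dioxaborolane-4,5-dicarboxamide (1.2 equiv), −10 °C to rt; aq. NH4Cl, no peroxide
Reagents that add atoms: diiodomethane ICI
Why: Charette asymmetric Simmons–Smith cyclopropanation, in which the zinc alkoxide is bound by the (4R,5R)-dioxaborolane that steers stereospecific CH2 transfer (E alkene to trans ring) to the face giving the (1S,2S) cyclopropane, anti to the carbinol, by reagent control over the weak syn preference of E-allylic alcohols.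

**Step 16**
Reactants: 23 (6R)-6-{(S)-hydroxy[(1S,2S)-2-(4,4,5,5-tetramethyl-1,3,2-dioxaborolan-2-yl)cyclopropyl]methyl}-5,6-dihydro-2H-pyran-2-one
Product: 24 [(1S,2S)-2-{(S)-hydroxy[(2R)-6-oxo-3,6-dihydro-2H-pyran-2-yl]methyl}cyclopropyl]boronic acid
Conditions: NaIO4, NH4OAc, acetone/H2O, rt
Reagents that add atoms: water O
Why: Oxidative pinacol removal, in which periodate destroys the pinacol released in the hydrolysis equilibrium and pulls it to the free boronic acid, the substrate itself carrying no 1,2-diol.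

**Step 17**
Reactants: 9 S-phenyl (2S)-2-{[(2Z)-3-(4-methoxyphenyl)prop-2-enoyl]oxy}propanethioate; 24 [(1S,2S)-2-{(S)-hydroxy[(2R)-6-oxo-3,6-dihydro-2H-pyran-2-yl]methyl}cyclopropyl]boronic acid
Product: 25 brevipolide I, (2S)-1-[(1S,2S)-2-{(S)-hydroxy[(2R)-6-oxo-3,6-dihydro-2H-pyran-2-yl]methyl}cyclopropyl]-1-oxopropan-2-yl (2Z)-3-(4-methoxyphenyl)prop-2-enoate
Conditions: Pd2(dba)3 (2.5 mol %), P(OEt)3 (20 mol %), CuTC (CuO2C-C4H3S, 1.6 equiv), THF, rt to 45 °C, argon; 24 (1.3 equiv)
Reagents that add atoms: none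
Why: Proposed new method: a base-free Pd/Cu thioester–boronic acid ketone synthesis extended to a stereodefined secondary cyclopropylboronic acid, in which the monovalent copper carboxylate binds the thiolate sulfur (opening the C(acyl)–S bond to oxidative addition at zerovalent palladium) while its carboxylate activates boron, so that the cyclopropyl group, whose C–B bond has high s character, transmetalates with retention and reductive elimination forms the C(=O)–cyclopropyl bond with no base present to epimerise the α-acyloxy ketone, isomerise the Z-enoate or acylate the free hydroxyl; the closest known reactions are the Liebeskind–Srogl coupling of thioesters with aryl and alkenyl boronic acids (including α-amino thioesters without racemisation) and the Ag2O-promoted Suzuki acylation of trans-cyclopropylboronic acids with acid chlorides, which goes with retention.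

**Compound list**
1 | anisole | COc1ccccc1 | starting material
2 | 4-iodoanisole | COc1ccc(I)cc1 | intermediate
3 | ethyl propiolate | CCOC(=O)C#C | starting material
4 | ethyl 3-(4-methoxyphenyl)prop-2-ynoate | CCOC(=O)C#Cc1ccc(OC)cc1 | intermediate
5 | ethyl (2Z)-3-(4-methoxyphenyl)prop-2-enoate | CCOC(=O)/C=C\c1ccc(OC)cc1 | intermediate
6 | (2Z)-3-(4-methoxyphenyl)prop-2-enoic acid | OC(=O)/C=C\c1ccc(OC)cc1 | intermediate
7 | methyl (2R)-2-hydroxypropanoate | C[C@@H](O)C(=O)OC | starting material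
8 | S-phenyl (2R)-2-hydroxypropanethioate | C[C@@H](O)C(=O)Sc1ccccc1 | intermediate
9 | S-phenyl (2S)-2-{[(2Z)-3-(4-methoxyphenyl)prop-2-enoyl]oxy}propanethioate | COc1ccc(/C=C\C(=O)O[C@@H](C)C(=O)Sc2ccccc2)cc1 | intermediate
10 | ethynyl(trimethyl)silane | C[Si](C)(C)C#C | starting material
11 | acrolein | C=CC=O | starting material
12 | lithium (trimethylsilyl)acetylide | C[Si](C)(C)C#C[Li] | intermediate
13 | rac-5-(trimethylsilyl)pent-1-en-4-yn-3-ol | C[Si](C)(C)C#CC(O)C=C | intermediate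
14 | (1S)-1-[(2R)-oxiran-2-yl]-3-(trimethylsilyl)prop-2-yn-1-ol | C[Si](C)(C)C#C[C@H](O)[C@H]1CO1 | intermediate
15 | tert-butyl(dimethyl){[(1S)-1-[(2R)-oxiran-2-yl]-3-(trimethylsilyl)prop-2-yn-1-yl]oxy}silane | C[Si](C)(C)C#C[C@H](O[Si](C)(C)C(C)(C)C)[C@H]1CO1 | intermediate
16 | ethyl 3-lithioprop-2-ynoate (lithium ethyl propiolate) | CCOC(=O)C#C[Li] | intermediate
17 | ethyl (5R,6S)-6-{[tert-butyl(dimethyl)silyl]oxy}-5-hydroxy-8-(trimethylsilyl)octa-2,7-diynoate | C[Si](C)(C)C#C[C@H](O[Si](C)(C)C(C)(C)C)[C@H](O)CC#CC(=O)OCC | intermediate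
18 | ethyl (2Z,5R,6S)-6-{[tert-butyl(dimethyl)silyl]oxy}-5-hydroxy-8-(trimethylsilyl)oct-2-en-7-ynoate | C[Si](C)(C)C#C[C@H](O[Si](C)(C)C(C)(C)C)[C@H](O)C/C=C\C(=O)OCC | intermediate
19 | (6R)-6-[(1S)-1-{[tert-butyl(dimethyl)silyl]oxy}-3-(trimethylsilyl)prop-2-yn-1-yl]-5,6-dihydro-2H-pyran-2-one | C[Si](C)(C)C#C[C@H](O[Si](C)(C)C(C)(C)C)[C@H]1CC=CC(=O)O1 | intermediate
20 | (6R)-6-[(1S)-1-{[tert-butyl(dimethyl)silyl]oxy}prop-2-yn-1-yl]-5,6-dihydro-2H-pyran-2-one | C#C[C@H](O[Si](C)(C)C(C)(C)C)[C@H]1CC=CC(=O)O1 | intermediate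
21 | (6R)-6-[(1S,2E)-1-{[tert-butyl(dimethyl)silyl]oxy}-3-(4,4,5,5-tetramethyl-1,3,2-dioxaborolan-2-yl)prop-2-en-1-yl]-5,6-dihydro-2H-pyran-2-one | CC1(C)OB(/C=C/[C@H](O[Si](C)(C)C(C)(C)C)[C@H]2CC=CC(=O)O2)OC1(C)C | intermediate
22 | (6R)-6-[(1S,2E)-1-hydroxy-3-(4,4,5,5-tetramethyl-1,3,2-dioxaborolan-2-yl)prop-2-en-1-yl]-5,6-dihydro-2H-pyran-2-one | CC1(C)OB(/C=C/[C@H](O)[C@H]2CC=CC(=O)O2)OC1(C)C | intermediate
23 | (6R)-6-{(S)-hydroxy[(1S,2S)-2-(4,4,5,5-tetramethyl-1,3,2-dioxaborolan-2-yl)cyclopropyl]methyl}-5,6-dihydro-2H-pyran-2-one | CC1(C)OB([C@H]2C[C@@H]2[C@H](O)[C@H]2CC=CC(=O)O2)OC1(C)C | intermediate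
24 | [(1S,2S)-2-{(S)-hydroxy[(2R)-6-oxo-3,6-dihydro-2H-pyran-2-yl]methyl}cyclopropyl]boronic acid | OB(O)[C@H]1C[C@@H]1[C@H](O)[C@H]1CC=CC(=O)O1 | intermediate
25 | brevipolide I | COc1ccc(/C=C\C(=O)O[C@@H](C)C(=O)[C@H]2C[C@@H]2[C@H](O)[C@H]2CC=CC(=O)O2)cc1 | target

**Totals**
Total step count: 17.
Longest linear sequence: 11 steps (steps 7 to 17, from 10 and 11 to 25); the west branch is 6 steps (steps 1 to 4, 6 and 17), with step 5 as a one-step side branch.

**Three steps most likely to fail**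

Step 17 (the proposed new coupling). The risks are slow transmetalation of the secondary cyclopropyl group, loss of CO from the acyl–palladium intermediate and protodeboronation. The fallback uses known chemistry, sets out from 9 and 23 and comes back at 25. It replaces the thioester/copper carboxylate coupling with the known silver oxide-promoted Suzuki acylation of trans-cyclopropylboronic acids by acid chlorides, which needs the carbinol protected. Thioester 9 is hydrolysed with AgNO3 and 2,6-lutidine in THF/H2O to the acid (2S)-2-{[(2Z)-3-(4-methoxyphenyl)prop-2-enoyl]oxy}propanoic acid F6. 1-Chloro-N,N,2-trimethylprop-1-en-1-amine in CH2Cl2 turns it into the acid chloride (2S)-2-{[(2Z)-3-(4-methoxyphenyl)prop-2-enoyl]oxy}propanoyl chloride F7. In parallel 23 is silylated (TESOTf, 2,6-lutidine) to the triethylsilyl ether (6R)-6-{(S)-[(triethylsilyl)oxy][(1S,2S)-2-(4,4,5,5-tetramethyl-1,3,2-dioxaborolan-2-yl)cyclopropyl]methyl}-5,6-dihydro-2H-pyran-2-one F8. NaIO4/NH4OAc then frees the boronic acid [(1S,2S)-2-{(S)-[(triethylsilyl)oxy][(2R)-6-oxo-3,6-dihydro-2H-pyran-2-yl]methyl}cyclopropyl]boronic acid F9. F7 and F9 are joined with PdCl2(dppf), Ag2O and K2CO3 in toluene at 80 °C, with retention at the cyclopropane, to the silyl-protected ketone (2S)-1-[(1S,2S)-2-{(S)-[(triethylsilyl)oxy][(2R)-6-oxo-3,6-dihydro-2H-pyran-2-yl]methyl}cyclopropyl]-1-oxopropan-2-yl (2Z)-3-(4-methoxyphenyl)prop-2-enoate F10. HF·pyridine then gives 25.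

Step 15 (anti-selective cyclopropanation of a borylated secondary allylic alcohol). The risks are an insufficient override of the substrate's syn preference and interference by the pinacol boronate. The fallback sets out from 21 and comes back at 24. It moves stereocontrol from hydroxyl delivery to a chiral auxiliary on boron, with the carbinol left silylated. NaIO4/NH4OAc frees the alkenylboronic acid [(1E,3S)-3-{[tert-butyl(dimethyl)silyl]oxy}-3-[(2R)-6-oxo-3,6-dihydro-2H-pyran-2-yl]prop-1-en-1-yl]boronic acid F3. Condensation with (2S,3S)-N,N,N',N'-tetramethyltartramide over 4 Å sieves gives the chiral boronic ester (4S,5S)-2-[(1E,3S)-3-{[tert-butyl(dimethyl)silyl]oxy}-3-[(2R)-6-oxo-3,6-dihydro-2H-pyran-2-yl]prop-1-en-1-yl]-N,N,N',N'-tetramethyl-1,3,2-dioxaborolane-4,5-dicarboxamide F4. Simmons–Smith cyclopropanation (Et2Zn, CH2I2) under control of the boron-bound tartramide, a known route to trans-cyclopropylboronic acids, gives the cyclopropyl boronic ester (4S,5S)-2-[(1S,2S)-2-{(S)-{[tert-butyl(dimethyl)silyl]oxy}[(2R)-6-oxo-3,6-dihydro-2H-pyran-2-yl]methyl}cyclopropyl]-N,N,N',N'-tetramethyl-1,3,2-dioxaborolane-4,5-dicarboxamide F5. The antipodal tartramide is used if the pairing with the silyloxy centre proves mismatched. Aqueous HF in MeCN hydrolyses the boronic ester and removes the silyl group to give 24.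

Step 11 (semi-hydrogenation of the ynoate beside a second alkyne). The risk is partial reduction of the silyl alkyne or over-reduction. The fallback sets out from 15 and comes back at 19, building the lactone by ring-closing metathesis instead. CH2=CHMgBr with CuI (10 mol %) in THF at −40 °C opens the epoxide to the homoallylic alcohol (3S,4R)-3-{[tert-butyl(dimethyl)silyl]oxy}-1-(trimethylsilyl)hept-6-en-1-yn-4-ol F1. Acryloyl chloride and iPr2NEt give the acrylate (3S,4R)-3-{[tert-butyl(dimethyl)silyl]oxy}-1-(trimethylsilyl)hept-6-en-1-yn-4-yl prop-2-enoate F2. The second-generation Grubbs catalyst RuCl2(=CHPh)(PCy3)(H2IMes) in CH2Cl2 at 40 °C closes the ring to 19; the hindered silyl alkyne is a poor enyne partner.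

**Further compounds**
F1 | step 11 | (3S,4R)-3-{[tert-butyl(dimethyl)silyl]oxy}-1-(trimethylsilyl)hept-6-en-1-yn-4-ol | C[Si](C)(C)C#C[C@H](O[Si](C)(C)C(C)(C)C)[C@H](O)CC=C
F2 | step 11 | (3S,4R)-3-{[tert-butyl(dimethyl)silyl]oxy}-1-(trimethylsilyl)hept-6-en-1-yn-4-yl prop-2-enoate | C[Si](C)(C)C#C[C@H](O[Si](C)(C)C(C)(C)C)[C@H](OC(=O)C=C)CC=C
F3 | step 15 | [(1E,3S)-3-{[tert-butyl(dimethyl)silyl]oxy}-3-[(2R)-6-oxo-3,6-dihydro-2H-pyran-2-yl]prop-1-en-1-yl]boronic acid | OB(O)/C=C/[C@H](O[Si](C)(C)C(C)(C)C)[C@H]1CC=CC(=O)O1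
F4 | step 15 | (4S,5S)-2-[(1E,3S)-3-{[tert-butyl(dimethyl)silyl]oxy}-3-[(2R)-6-oxo-3,6-dihydro-2H-pyran-2-yl]prop-1-en-1-yl]-N,N,N',N'-tetramethyl-1,3,2-dioxaborolane-4,5-dicarboxamide | CN(C)C(=O)[C@@H](OB(/C=C/[C@H](O[Si](C)(C)C(C)(C)C)[C@H]2CC=CC(=O)O2)O1)[C@H]1C(=O)N(C)C
F5 | step 15 | (4S,5S)-2-[(1S,2S)-2-{(S)-{[tert-butyl(dimethyl)silyl]oxy}[(2R)-6-oxo-3,6-dihydro-2H-pyran-2-yl]methyl}cyclopropyl]-N,N,N',N'-tetramethyl-1,3,2-dioxaborolane-4,5-dicarboxamide | CN(C)C(=O)[C@@H](OB([C@H]2C[C@@H]2[C@H](O[Si](C)(C)C(C)(C)C)[C@H]2CC=CC(=O)O2)O1)[C@H]1C(=O)N(C)C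
F6 | step 17 | (2S)-2-{[(2Z)-3-(4-methoxyphenyl)prop-2-enoyl]oxy}propanoic acid | COc1ccc(/C=C\C(=O)O[C@@H](C)C(=O)O)cc1
F7 | step 17 | (2S)-2-{[(2Z)-3-(4-methoxyphenyl)prop-2-enoyl]oxy}propanoyl chloride | COc1ccc(/C=C\C(=O)O[C@@H](C)C(Cl)=O)cc1
F8 | step 17 | (6R)-6-{(S)-[(triethylsilyl)oxy][(1S,2S)-2-(4,4,5,5-tetramethyl-1,3,2-dioxaborolan-2-yl)cyclopropyl]methyl}-5,6-dihydro-2H-pyran-2-one | CC1(C)OB([C@H]2C[C@@H]2[C@H](O[Si](CC)(CC)CC)[C@H]2CC=CC(=O)O2)OC1(C)C
F9 | step 17 | [(1S,2S)-2-{(S)-[(triethylsilyl)oxy][(2R)-6-oxo-3,6-dihydro-2H-pyran-2-yl]methyl}cyclopropyl]boronic acid | OB(O)[C@H]1C[C@@H]1[C@H](O[Si](CC)(CC)CC)[C@H]1CC=CC(=O)O1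
F10 | step 17 | (2S)-1-[(1S,2S)-2-{(S)-[(triethylsilyl)oxy][(2R)-6-oxo-3,6-dihydro-2H-pyran-2-yl]methyl}cyclopropyl]-1-oxopropan-2-yl (2Z)-3-(4-methoxyphenyl)prop-2-enoate | COc1ccc(/C=C\C(=O)O[C@@H](C)C(=O)[C@H]2C[C@@H]2[C@H](O[Si](CC)(CC)CC)[C@H]2CC=CC(=O)O2)cc1
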